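We start from the amounts: ochre holds 0.050 M of free monomer with 0.14 mol% of initiator on it, and amber holds the same free monomer with 0.2 mol%.

- ochre: free monomer 0.050 M; initiator 0.14 mol%; time 1.0 h
- amber: free monomer 0.050 M; initiator 0.2 mol%; time 1.0 h

* which of the two ends with the longer chains by the average number of monomer units in a chain (living and dead chains, two that joined counted as one) ("neither" if they lie within 10%) (ochre / amber / neither)
* average number of monomer units in a chain (living and dead chains, two that joined counted as one) at the end, ochre
* average number of monomer units in a chain (living and dead chains, two that joined counted as one) at the end, amber

- for a step with 2 of a species take k times the square, and two of it per event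
- the average divides the monomer in chains by the number of chains, living and dead together; two radicals that join make one chain
- run time (ochre): 1.0 h

    initiator → 2 initiating radical (k1 = 0.0055 s⁻¹)
    free monomer + initiating radical → growing radical + monomer in chains (k2 = 1.7 × 10⁷ L mol⁻¹ s⁻¹)
    free monomer + growing radical → monomer in chains + growing radical, rate k3*[growing radical]*[free monomer] (k3 = 2.9 × 10⁵ L mol⁻¹ s⁻¹)
    2 growing radical → dead chain (k4 = 1 × 10⁸ L mol⁻¹ s⁻¹)
    free monomer → decomposition product (k5 = 8.5 × 10⁻⁵ s⁻¹)

1. We count chains first. One initiator gives two initiating radicals, each starts one growing radical, and two growing radicals join into one dead chain. So one initiator ends as one chain.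

2. Once the initiator has all made chains, the average can therefore reach at best c(free monomer) charged over c(initiator) charged; while initiator is still unreacted there are fewer chains, and this ratio is no bound. For ochre this ratio is 714; we call it the ceiling, the monomer units on offer per chain. For amber it is 500.

3. Is the initiator used up? Its half-life is 2.10 min, and the hour holds 28.6 of them, so hardly any initiator stays.

4. Is one number enough? In ochre at the start, radical supply balances joining at c(growing radical) = 6.20 × 10⁻⁸ M. At that level free monomer goes into chains by a pseudo-first-order loss, and decomposition takes 0.472% of what reacts. We take this starting share for the whole run, as an estimate.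

5. The radical level falls with the root of the initiator, so it lasts about two initiator lifetimes. Over them, ochre's free monomer sees 6.54 of its own lifetimes, which leaves 0.144%.

6. Our reckoning takes these small shares off the ceiling and gives 710 for ochre and 498 for amber, so ochre has the longer chains.

The forecast says ochre, with 709 and 497, on these grounds: “the lower-initiator ochre charge gives the longer chains”.

The simulation gives ochre, with 709 for ochre and 498 for amber, against our 710 and 498.

Ochre ends at 709, just under its ceiling of 714. A neighbour like ochre with 0.24 mol% of initiator has a ceiling of 417 and stands at 415. Has ochre come to rest? Left for 10.0 h, its average reads 709, and monomer in chains stays at 99.3% of the charge. Free monomer still falls from 0.0955% to 0.00605% of the charge, and decomposition product rises from 0.606% to 0.695%. Growing radical falls from 7.95 × 10⁻¹² M to 1.52 × 10⁻¹³ M.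

(The numbers of this flask were drawn at random within sensible limits; the run is a simulation.)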